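**Plan**
- Retrosynthesis: the three benzyl ethers come off last; ring C of the acacetin half is cut at O1–C2 (cyclodehydration) and C3–C4 (ester–ketone Claisen), which leaves a methyl 3-aryloxy-2,4,6-trihydroxybenzoate.
- Ring A of the acacetin half is then cut at C7–C8 (Claisen cyclisation), at C4a–C8a (C-acylation of dimethyl acetonedicarboxylate) and at the O–CH2 bond to the 4'-oxygen of apigenin.
- Enabling feature: C8 of the acacetin half carries the aryloxy group between the oxygen-bearing carbons C7 and C8a of a 1,3,5-trioxygenated ring A whose C4a holds the carbonyl carbon C4. This is the pattern produced when ArOCH2–CO–CH(CO2Me)–CO–CH2–CO2Me folds head to tail.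
- Forward: the apigenin half is taken intact from apigenin, its 4'-oxygen is alkylated at an sp3 carbon, the chain is assembled, ring A is closed (step 6), then ring C (steps 8–9) with ring B from 4'-methoxyacetophenone, then hydrogenolysis.
- Stereochemistry: none to set.

Key step: step 6

Assumption: the target has no stereocentre and the diaryl ether axis rotates freely, so the compound is achiral and the route needs no stereocontrol.

**Step 1**
Reactants: 1 apigenin
Product: 2 7-O-benzylapigenin [7-(benzyloxy)-5-hydroxy-2-(4-hydroxyphenyl)-4H-chromen-4-one]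
Conditions: BnBr (1.05 equiv), K2CO3 (1.1 equiv), DMF, 0 °C → rt
Reagents that add atoms: benzyl bromide, BrCc1ccccc1
Why: Williamson etherification in which one equivalent of mild base ionises the 7-OH, the most acidic phenol (para to the pyranone carbonyl), ahead of the 4'-OH while the chelated 5-OH stays inert, and any 7,4'-dibenzyl ether should be removable by crystallisation or chromatography.

**Step 2**
Reactants: 2 7-O-benzylapigenin; 3 methyl bromoacetate
Product: 4 methyl 2-{4-[7-(benzyloxy)-5-hydroxy-4-oxo-4H-chromen-2-yl]phenoxy}acetate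
Conditions: K2CO3 (1.5 equiv), acetone, reflux
Reagents that add atoms: none
Why: Williamson etherification of the only unchelated phenol left (4'-OH) with a highly SN2-reactive α-halo ester, the hydrogen-bonded 5-OH not being alkylated by carbonate under these conditions.

**Step 3**
Reactants: 4 methyl aryloxyacetate
Product: 5 2-{4-[7-(benzyloxy)-5-hydroxy-4-oxo-4H-chromen-2-yl]phenoxy}acetic acid
Conditions: LiOH·H2O (2 equiv), THF–H2O, rt; then 1 M HCl
Reagents that add atoms: lithium hydroxide, [Li+].[OH-]
Why: Ester saponification at room temperature, which leaves the flavone ring (opened only by hot concentrated alkali), the benzyl ether and the aryl alkyl ether untouched, and acidification should precipitate the acid.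

**Step 4**
Reactants: 5 aryloxyacetic acid
Product: 6 2-{4-[7-(benzyloxy)-5-hydroxy-4-oxo-4H-chromen-2-yl]phenoxy}acetyl chloride
Conditions: (COCl)2 (1.2 equiv), DMF (cat.), CH2Cl2, 0 °C → rt; evaporate, use crude
Reagents that add atoms: oxalyl chloride, O=C(Cl)C(Cl)=O
Why: Acid chloride formation via the chloroiminium species from oxalyl chloride and DMF under base-free conditions, in which the chelated 5-OH is too poor a nucleophile to be acylated and all by-products are volatile.

**Step 5**
Reactants: 6 aryloxyacetyl chloride; 7 dimethyl 3-oxopentanedioate (dimethyl 1,3-acetonedicarboxylate)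
Product: 8 dimethyl 2-({4-[7-(benzyloxy)-5-hydroxy-4-oxo-4H-chromen-2-yl]phenoxy}acetyl)-3-oxopentanedioate (enolised triketo diester)
Conditions: 7 (1.1 equiv), MgCl2 (1.1 equiv), pyridine (2.2 equiv), CH2Cl2, 0 °C; then 6, 0 °C → rt; 1 M HCl work-up
Reagents that add atoms: none
Why: C-acylation of a magnesium enolate (MgCl2/amine acylation of a 1,3-dicarbonyl compound) at the carbon between ketone and ester, the product being held as the non-nucleophilic Mg chelate of the tricarbonyl methine so that di- and O-acylation are suppressed, with pyridine chosen over a stronger amine to limit ketene formation from the aryloxyacetyl chloride.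

**Step 6**
Reactants: 8 triketo diester
Product: 9 methyl 3-{4-[7-(benzyloxy)-5-hydroxy-4-oxo-4H-chromen-2-yl]phenoxy}-2,4,6-trihydroxybenzoate
Conditions: Mg(OMe)2 (8 equiv), MeOH–THF, reflux; then cold 1 M HCl
Reagents that add atoms: none
Why: Proposed new method: Mg(OMe)2 turns 8 into a magnesium-chelated polyanion in which metal ions bound between the methine ester and the flanking ketone oxygens fold the chain into a U, and reversible deprotonation of the ArOCH2 group (acidified by the adjacent metal-bound ketone and by the inductive pull of the aryloxy oxygen) gives a dienolate whose terminal carbon (future C8) adds to the remote ester carbonyl (future C7); loss of methoxide gives a cyclohexane-1,3,5-trione that enolises to the aromatic ring. The closest known reactions are the Mg(OMe)2- or alkoxide-mediated Claisen cyclisations of 3,5,7-triketo esters to acylphloroglucinols and the Dieckmann closure in the malonate/acetonedicarboxylate synthesis of phloroglucinol carboxylates, where the attacking carbon lies between two carbonyl groups instead of being a ketone α-carbon that carries an ether oxygen. Ring A closes in a 6-(enolendo)-exo-trig mode and no stereocentre is created. The step needs C-acylation to prevail over O-acylation through the enol oxygen of the aryloxyacetyl ketone (4-hydroxy-2-pyranone formation): every other C–C closure open to 8 would be four-membered, the pyranone is expected to be reopened by methoxide under these conditions, and aromatisation makes the carbocycle the irreversible sink. Methyl esters with methoxide keep transesterification degenerate, and the fully chelated tricarbonyl anion is protected against retro-Claisen cleavage.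

**Step 7**
Reactants: 9 phloroglucinol carboxylate
Product: 10 methyl 4,6-bis(benzyloxy)-3-{4-[7-(benzyloxy)-5-hydroxy-4-oxo-4H-chromen-2-yl]phenoxy}-2-hydroxybenzoate
Conditions: BnBr (2.1 equiv), K2CO3 (2.2 equiv), DMF, 0 °C → rt
Reagents that add atoms: benzyl bromide, BrCc1ccccc1
Why: Williamson etherification under mild carbonate conditions in which the unchelated 4-OH reacts first and the 6-OH second, whereas the 2-OH (hydrogen-bonded to the ester and buttressed by the ortho aryloxy group) and the chelated flavone 5-OH should stay free, by analogy with the partial alkylation of 3-substituted phloroacyl compounds.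

**Step 8**
Reactants: 10 dibenzyl ether ester; 11 4'-methoxyacetophenone
Product: 12 1-[4,6-bis(benzyloxy)-3-{4-[7-(benzyloxy)-5-hydroxy-4-oxo-4H-chromen-2-yl]phenoxy}-2-hydroxyphenyl]-3-(4-methoxyphenyl)propane-1,3-dione
Conditions: 11 (3 equiv), LiHMDS (6 equiv), THF, −78 °C → rt; aq HCl work-up
Reagents that add atoms: none
Why: Crossed ester–ketone Claisen condensation in which excess lithium enolate of 11 adds to the lithium-chelated, non-enolisable salicylate ester and the equilibrium is pulled forward by deprotonation of the β-diketone, both phenols being masked as lithium phenoxides.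

**Step 9**
Reactants: 12 β-diketone
Product: 13 5,7-bis(benzyloxy)-8-{4-[7-(benzyloxy)-5-hydroxy-4-oxo-4H-chromen-2-yl]phenoxy}-2-(4-methoxyphenyl)-4H-chromen-4-one
Conditions: p-TsOH·H2O (0.2 equiv), toluene, 90 °C
Reagents that add atoms: none
Why: Acid-catalysed cyclodehydration of an o-hydroxyaryl 1,3-diketone (the ring-closing stage of the Baker–Venkataraman flavone synthesis), in which the single free phenol of that ring, the one ortho to the aryloxy group, adds to the anisoyl carbonyl so that the ether can only end up at C8.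

**Step 10**
Reactants: 13 tribenzyl biflavone ether
Product: 14 5,7-dihydroxy-8-[4-(5,7-dihydroxy-4-oxo-4H-chromen-2-yl)phenoxy]-2-(4-methoxyphenyl)-4H-chromen-4-one (target)
Conditions: H2 (1 atm), 10% Pd/C, THF–MeOH, rt
Reagents that add atoms: none
Why: Catalytic hydrogenolysis of the three aryl benzyl ethers, under which the flavone C2=C3 bonds (vinylogous esters), the diaryl ether and the methyl ether should be inert if the reaction is stopped at the calculated hydrogen uptake.

**Compound list**
1 | apigenin | Oc1ccc(-c2cc(=O)c3c(O)cc(O)cc3o2)cc1 | starting material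
2 | 7-O-benzylapigenin | Oc1ccc(-c2cc(=O)c3c(O)cc(OCc4ccccc4)cc3o2)cc1 | intermediate
3 | methyl bromoacetate | COC(=O)CBr | starting material
4 | methyl 2-{4-[7-(benzyloxy)-5-hydroxy-4-oxo-4H-chromen-2-yl]phenoxy}acetate | COC(=O)COc1ccc(-c2cc(=O)c3c(O)cc(OCc4ccccc4)cc3o2)cc1 | intermediate
5 | 2-{4-[7-(benzyloxy)-5-hydroxy-4-oxo-4H-chromen-2-yl]phenoxy}acetic acid | OC(=O)COc1ccc(-c2cc(=O)c3c(O)cc(OCc4ccccc4)cc3o2)cc1 | intermediate
6 | 2-{4-[7-(benzyloxy)-5-hydroxy-4-oxo-4H-chromen-2-yl]phenoxy}acetyl chloride | ClC(=O)COc1ccc(-c2cc(=O)c3c(O)cc(OCc4ccccc4)cc3o2)cc1 | intermediate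
7 | dimethyl 3-oxopentanedioate | COC(=O)CC(=O)CC(=O)OC | starting material
8 | dimethyl 2-({4-[7-(benzyloxy)-5-hydroxy-4-oxo-4H-chromen-2-yl]phenoxy}acetyl)-3-oxopentanedioate (drawn as the triketo form) | COC(=O)CC(=O)C(C(=O)OC)C(=O)COc1ccc(-c2cc(=O)c3c(O)cc(OCc4ccccc4)cc3o2)cc1 | intermediate
9 | methyl 3-{4-[7-(benzyloxy)-5-hydroxy-4-oxo-4H-chromen-2-yl]phenoxy}-2,4,6-trihydroxybenzoate | COC(=O)c1c(O)cc(O)c(Oc2ccc(-c3cc(=O)c4c(O)cc(OCc5ccccc5)cc4o3)cc2)c1O | intermediate
10 | methyl 4,6-bis(benzyloxy)-3-{4-[7-(benzyloxy)-5-hydroxy-4-oxo-4H-chromen-2-yl]phenoxy}-2-hydroxybenzoate | COC(=O)c1c(OCc2ccccc2)cc(OCc2ccccc2)c(Oc2ccc(-c3cc(=O)c4c(O)cc(OCc5ccccc5)cc4o3)cc2)c1O | intermediate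
11 | 4'-methoxyacetophenone | COc1ccc(C(C)=O)cc1 | starting material
12 | 1-[4,6-bis(benzyloxy)-3-{4-[7-(benzyloxy)-5-hydroxy-4-oxo-4H-chromen-2-yl]phenoxy}-2-hydroxyphenyl]-3-(4-methoxyphenyl)propane-1,3-dione | COc1ccc(C(=O)CC(=O)c2c(OCc3ccccc3)cc(OCc3ccccc3)c(Oc3ccc(-c4cc(=O)c5c(O)cc(OCc6ccccc6)cc5o4)cc3)c2O)cc1 | intermediate
13 | 5,7-bis(benzyloxy)-8-{4-[7-(benzyloxy)-5-hydroxy-4-oxo-4H-chromen-2-yl]phenoxy}-2-(4-methoxyphenyl)-4H-chromen-4-one | COc1ccc(-c2cc(=O)c3c(OCc4ccccc4)cc(OCc4ccccc4)c(Oc4ccc(-c5cc(=O)c6c(O)cc(OCc7ccccc7)cc6o5)cc4)c3o2)cc1 | intermediate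
14 | 5,7-dihydroxy-8-[4-(5,7-dihydroxy-4-oxo-4H-chromen-2-yl)phenoxy]-2-(4-methoxyphenyl)-4H-chromen-4-one | COc1ccc(-c2cc(=O)c3c(O)cc(O)c(Oc4ccc(-c5cc(=O)c6c(O)cc(O)cc6o5)cc4)c3o2)cc1 | target

**Step count and risks**
Total steps: 10. Longest linear sequence: 10 steps (from apigenin 1).

Steps most likely to fail:

Step 6 (new method). Carbanion formation at the aryloxymethylene may be too slow, so that the chain rests as the O-acylated pyranone or loses the aryloxyacetyl group by retro-Claisen cleavage. The fallback forges the diaryl ether by a copper-mediated Ullmann coupling; it sets out from 2 and returns at 10. Commercial methyl 2,4,6-trihydroxybenzoate would be dibenzylated (BnBr 2 equiv, K2CO3, DMF) to methyl 2,4-bis(benzyloxy)-6-hydroxybenzoate F1. Phenol-directed ortho-iodination (NIS, cat. TFA, MeCN) would then give methyl 4,6-bis(benzyloxy)-2-hydroxy-3-iodobenzoate F2, and protection of the phenol (MOMCl, NaH, DMF) would give methyl 4,6-bis(benzyloxy)-3-iodo-2-(methoxymethoxy)benzoate F3. Coupling of F3 with the 4'-phenol of 2 (CuI, 2,2,6,6-tetramethylheptane-3,5-dione, Cs2CO3, NMP, 110 °C) would give methyl 4,6-bis(benzyloxy)-3-{4-[7-(benzyloxy)-5-hydroxy-4-oxo-4H-chromen-2-yl]phenoxy}-2-(methoxymethoxy)benzoate F4. Removal of the MOM group (HCl, MeOH–THF) delivers 10 with the free hydroxyl fixed next to the ether by construction.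

Step 8. The ketone enolate may add too slowly to the doubly ortho-substituted, phenoxide-deactivated ester, so that enolate self-condensation or attack on the existing flavone takes over. The fallback replaces the enolate by an acetylide; it sets out from 10 and returns at 13. Aminolysis of the ester (MeNHOMe·HCl, AlMe3, toluene, 60 °C) would give the Weinreb amide 4,6-bis(benzyloxy)-3-{4-[7-(benzyloxy)-5-hydroxy-4-oxo-4H-chromen-2-yl]phenoxy}-2-hydroxy-N-methoxy-N-methylbenzamide F5. Addition of excess lithium (4-methoxyphenyl)acetylide (from commercial 4-ethynylanisole and n-BuLi, THF, −78 → 0 °C) would give the ynone 1-[4,6-bis(benzyloxy)-3-{4-[7-(benzyloxy)-5-hydroxy-4-oxo-4H-chromen-2-yl]phenoxy}-2-hydroxyphenyl]-3-(4-methoxyphenyl)prop-2-yn-1-one F6. Amine-mediated 6-endo cyclisation of the o-hydroxyaryl ynone through its only free phenol (Et2NH, EtOH–THF, reflux) closes the pyranone to 13.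

Step 7. Site selectivity between the two ester-flanked hydroxyls may be lost (benzylation at the buttressed 2-OH, or over-benzylation), which would send the later ring closure to the wrong oxygen. The fallback inverts the logic to exhaustive protection followed by selective cleavage; it sets out from 9 and returns at 10. Forcing benzylation (BnBr excess, K2CO3, DMF, 70 °C) would give methyl 2,4,6-tris(benzyloxy)-3-{4-[5,7-bis(benzyloxy)-4-oxo-4H-chromen-2-yl]phenoxy}benzoate F7. Chelation-directed debenzylation (MgBr2·OEt2, toluene–Et2O, reflux) is expected to cleave only the two benzyl ethers that sit beside a carbonyl and are crowded on the other side: the flavone 5-O-benzyl (peri to C4=O) and the benzoate 2-O-benzyl (between the ester and the aryloxy group). This gives 10.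

**Further compounds**
F1 | step 6 | methyl 2,4-bis(benzyloxy)-6-hydroxybenzoate | COC(=O)c1c(O)cc(OCc2ccccc2)cc1OCc1ccccc1
F2 | step 6 | methyl 4,6-bis(benzyloxy)-2-hydroxy-3-iodobenzoate | COC(=O)c1c(OCc2ccccc2)cc(OCc2ccccc2)c(I)c1O
F3 | step 6 | methyl 4,6-bis(benzyloxy)-3-iodo-2-(methoxymethoxy)benzoate | COCOc1c(I)c(OCc2ccccc2)cc(OCc2ccccc2)c1C(=O)OC
F4 | step 6 | methyl 4,6-bis(benzyloxy)-3-{4-[7-(benzyloxy)-5-hydroxy-4-oxo-4H-chromen-2-yl]phenoxy}-2-(methoxymethoxy)benzoate | COCOc1c(Oc2ccc(-c3cc(=O)c4c(O)cc(OCc5ccccc5)cc4o3)cc2)c(OCc2ccccc2)cc(OCc2ccccc2)c1C(=O)OC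
F5 | step 8 | 4,6-bis(benzyloxy)-3-{4-[7-(benzyloxy)-5-hydroxy-4-oxo-4H-chromen-2-yl]phenoxy}-2-hydroxy-N-methoxy-N-methylbenzamide | CON(C)C(=O)c1c(OCc2ccccc2)cc(OCc2ccccc2)c(Oc2ccc(-c3cc(=O)c4c(O)cc(OCc5ccccc5)cc4o3)cc2)c1O
F6 | step 8 | 1-[4,6-bis(benzyloxy)-3-{4-[7-(benzyloxy)-5-hydroxy-4-oxo-4H-chromen-2-yl]phenoxy}-2-hydroxyphenyl]-3-(4-methoxyphenyl)prop-2-yn-1-one | COc1ccc(C#CC(=O)c2c(OCc3ccccc3)cc(OCc3ccccc3)c(Oc3ccc(-c4cc(=O)c5c(O)cc(OCc6ccccc6)cc5o4)cc3)c2O)cc1
F7 | step 7 | methyl 2,4,6-tris(benzyloxy)-3-{4-[5,7-bis(benzyloxy)-4-oxo-4H-chromen-2-yl]phenoxy}benzoate | COC(=O)c1c(OCc2ccccc2)cc(OCc2ccccc2)c(Oc2ccc(-c3cc(=O)c4c(OCc5ccccc5)cc(OCc5ccccc5)cc4o3)cc2)c1OCc1ccccc1
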